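**Retrosynthetic overview**
1. Ring C (the pyranone) is cut at O1-C2 and C3-C4. This is possible because O1-C8a-C4a-C4(=O) is a salicylaldehyde raised to the acyl level, and C2(OAr)=C3 is the ynol ether of 4-methoxyphenol, capped at C3 with Me3Si.
2. Ring A is bought, not built. 2,4,6-Trihydroxybenzaldehyde is C-prenylated (future C8) and bis-MOM protected, so that only the hydroxyl between CHO and prenyl (future O1) stays free. This fixes the 8-prenyl ring fusion.
3. The ynol ether comes from 4-methoxyphenol and trichloroethylene through the dichlorovinyl ether, n-BuLi and Me3SiCl.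
4. Ring order: ring A and the anisyl ring are present from the start, and ring C is the only ring formed (step 5). C3-Si cleavage and MOM hydrolysis end the route.

Key step: step 5

Remark: the target has no stereocentre and no configured double bond, and 2,4,6-trihydroxybenzaldehyde is taken as a commercial compound.

**Step 1**
Reactants: 1 2,4,6-trihydroxybenzaldehyde; 2 prenyl bromide
Product: 3 2,4,6-trihydroxy-3-(3-methylbut-2-en-1-yl)benzaldehyde
Conditions: KOH (1.0 equiv), H2O, 0 °C; 2 (0.9 equiv), 0 °C → rt
Reagents that add atoms: none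
Why: C-alkylation of an ambident acylphloroglucinol phenoxide: in water the oxygens are hydrogen-bonded, so the soft allylic bromide is taken up at the two equivalent, doubly activated ring carbons C3/C5, and a slight deficit of 2 holds back a second prenylation.

**Step 2**
Reactants: 3 2,4,6-trihydroxy-3-(3-methylbut-2-en-1-yl)benzaldehyde
Product: 4 2-hydroxy-4,6-bis(methoxymethoxy)-3-(3-methylbut-2-en-1-yl)benzaldehyde
Conditions: MOMCl (2.2 equiv), i-Pr2NEt (2.5 equiv), CH2Cl2, 0 °C → rt
Reagents that add atoms: chloromethyl methyl ether (MOMCl), COCCl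
Why: MOM acetal formation (Williamson-type O-alkylation) under chelation and steric control: the unchelated 4-OH reacts first, then the 6-OH with one open flank, whereas the 2-OH wedged between CHO and prenyl keeps its hydrogen bond to the formyl oxygen and stays free.

**Step 3**
Reactants: 5 4-methoxyphenol; 6 trichloroethylene
Product: 8 1-{[(E)-1,2-dichloroethenyl]oxy}-4-methoxybenzene, via dichloroacetylene 7 (not isolated)
Conditions: K2CO3 (1.5 equiv), DMF, 70 °C
Reagents that add atoms: none
Why: Base-induced elimination of HCl from 6 to dichloroacetylene 7, followed by anti addition of the phenoxide (vinylation of a phenol by elimination-addition), gives the E-dichlorovinyl ether, and the aryl methyl ether is inert.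

**Step 4**
Reactants: 8 1-{[(E)-1,2-dichloroethenyl]oxy}-4-methoxybenzene
Product: 11 [(4-methoxyphenoxy)ethynyl]trimethylsilane, via chloroethynyl aryl ether 9 (not isolated), via lithium aryloxyacetylide 10 (not isolated)
Conditions: n-BuLi (2.2 equiv), THF, −78 → −40 °C; Me3SiCl (1.2 equiv), −78 °C → rt
Reagents that add atoms: chlorotrimethylsilane, C[Si](C)(C)Cl
Why: Dichlorovinyl ether route to ynol ethers: the first n-BuLi effects beta-elimination to chloroalkyne 9, the second effects chlorine-lithium exchange to acetylide 10, and C-silylation with Me3SiCl follows, an aryl ynol ether having no beta-hydrogen for retro-ene loss.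

**Step 5**
Reactants: 4 2-hydroxy-4,6-bis(methoxymethoxy)-3-(3-methylbut-2-en-1-yl)benzaldehyde; 11 [(4-methoxyphenoxy)ethynyl]trimethylsilane
Product: 12 5,7-bis(methoxymethoxy)-2-(4-methoxyphenoxy)-8-(3-methylbut-2-en-1-yl)-3-(trimethylsilyl)-4H-chromen-4-one
Conditions: [RhCl2(C5Me5)]2 (5 mol %), CsOAc (30 mol %), anhydrous Cu(OAc)2 (2.2 equiv), 4 Å sieves, PhMe, 80 °C, N2; 11 (1.5 equiv) added slowly
Reagents that add atoms: none
Why: Proposed new method: the phenoxide of 4 binds (C5Me5)Rh in the trivalent state and acetate-assisted cleavage of the formyl C-H bond gives the five-membered acyl rhodacycle Rh-C4-C4a-C8a-O1, exactly as in the closest known reaction type, the rhodium/Cu(OAc)2 oxidative annulation of salicylaldehydes with carbon-substituted internal alkynes to 2,3-disubstituted chromones, in which an oxygen-substituted alkyne has not been shown. Alkyne 11 is polarised by its donor oxygen and by silicon, so the electrophilic metal takes the silyl-bearing carbon (alpha-silyl-stabilised C-Rh bond, larger group next to the metal) and the aryloxy-bearing carbon becomes ketenium-like. A lone pair of the rhodium-bound O1 adds to that carbon (syn-oxyrhodation, O1-C2), and acyl-vinyl reductive elimination from the seven-membered rhodacycle Rh-C4-C4a-C8a-O1-C2-C3 forms C3-C4 and closes the six-membered pyranone ring C in a formal [4+2] sense, after which Cu(OAc)2 returns monovalent rhodium to the trivalent state. The selectivity needed is the orientation O1 to C(OAr) and C4 to C(SiMe3), which is the polarity-matched one: nucleophilic oxygen meets the oxygen-stabilised carbon and the electrophilic acyl carbon meets the nucleophilic remote carbon, the pairing that acylketenes show in [4+2] additions to vinyl ethers and ynamines and that acylpalladium species show toward vinyl ethers. The competing event is migration of the acyl ligand instead of O1 to the aryloxy-bearing carbon, and substrate 4 works against it because its aroyl carbon is hindered by the ortho OMOM group while its dialkoxy-substituted phenoxide is strongly electron-rich; the Me3Si cap also shuts off copper acetylide and alkyne dimerisation chemistry. No stereocentre is formed, the trisubstituted prenyl alkene is a poor ligand for (C5Me5)Rh, the MOM ethers tolerate the acetate-buffered medium, and slow addition of 11 over sieves limits its loss to acetic acid or water.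

**Step 6**
Reactants: 12 5,7-bis(methoxymethoxy)-2-(4-methoxyphenoxy)-8-(3-methylbut-2-en-1-yl)-3-(trimethylsilyl)-4H-chromen-4-one
Product: 13 5,7-bis(methoxymethoxy)-2-(4-methoxyphenoxy)-8-(3-methylbut-2-en-1-yl)-4H-chromen-4-one
Conditions: Bu4NF/AcOH (1:1, 1.2 equiv), THF, 0 °C → rt
Reagents that add atoms: none
Why: Fluoride-induced protodesilylation of a vinylsilane alpha to a carbonyl group: fluoride attacks silicon, acetic acid protonates C3 and keeps the medium free of hydroxide or alkoxide that could displace the C2 aryloxy group, the MOM ethers and the prenyl alkene are untouched, and material that has already lost silicon in step 5 is the same compound 13.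

**Step 7**
Reactants: 13 5,7-bis(methoxymethoxy)-2-(4-methoxyphenoxy)-8-(3-methylbut-2-en-1-yl)-4H-chromen-4-one
Product: 14 5,7-dihydroxy-2-(4-methoxyphenoxy)-8-(3-methylbut-2-en-1-yl)-4H-chromen-4-one (CNP0274214.0)
Conditions: 3 M aq. HCl, THF, 40 °C
Reagents that add atoms: none
Why: Acid-catalysed acetal hydrolysis (MOM cleavage): the 5-O-MOM group peri to the carbonyl goes first and the 7-O-MOM group follows, while a non-alcoholic medium and only mild warming avoid exchange of the C2 aryloxy group and closure of the 7-OH onto the prenyl alkene.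

**Compound list**
1 | 2,4,6-trihydroxybenzaldehyde | O=Cc1c(O)cc(O)cc1O | starting material
2 | prenyl bromide (1-bromo-3-methylbut-2-ene) | CC(C)=CCBr | starting material
3 | 2,4,6-trihydroxy-3-(3-methylbut-2-en-1-yl)benzaldehyde | O=Cc1c(O)cc(O)c(CC=C(C)C)c1O | intermediate
4 | 2-hydroxy-4,6-bis(methoxymethoxy)-3-(3-methylbut-2-en-1-yl)benzaldehyde | O=Cc1c(OCOC)cc(OCOC)c(CC=C(C)C)c1O | intermediate
5 | 4-methoxyphenol | COc1ccc(O)cc1 | starting material
6 | trichloroethylene | ClC=C(Cl)Cl | starting material
7 | dichloroacetylene (not isolated) | ClC#CCl | intermediate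
8 | 1-{[(E)-1,2-dichloroethenyl]oxy}-4-methoxybenzene | COc1ccc(O/C(Cl)=C\Cl)cc1 | intermediate
9 | 1-[(chloroethynyl)oxy]-4-methoxybenzene (not isolated) | COc1ccc(OC#CCl)cc1 | intermediate
10 | lithium (4-methoxyphenoxy)acetylide (not isolated) | COc1ccc(OC#C[Li])cc1 | intermediate
11 | [(4-methoxyphenoxy)ethynyl]trimethylsilane | C[Si](C)(C)C#COc1ccc(OC)cc1 | intermediate
12 | 5,7-bis(methoxymethoxy)-2-(4-methoxyphenoxy)-8-(3-methylbut-2-en-1-yl)-3-(trimethylsilyl)-4H-chromen-4-one | COCOc1cc(OCOC)c2c(c1CC=C(C)C)oc(Oc1ccc(OC)cc1)c([Si](C)(C)C)c2=O | intermediate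
13 | 5,7-bis(methoxymethoxy)-2-(4-methoxyphenoxy)-8-(3-methylbut-2-en-1-yl)-4H-chromen-4-one | COCOc1cc(OCOC)c2c(c1CC=C(C)C)oc(Oc1ccc(OC)cc1)cc2=O | intermediate
14 | 5,7-dihydroxy-2-(4-methoxyphenoxy)-8-(3-methylbut-2-en-1-yl)-4H-chromen-4-one | COc1ccc(Oc2cc(=O)c3c(O)cc(O)c(CC=C(C)C)c3o2)cc1 | target

**Totals**
Total step count: 7.
Longest linear sequence: 5 (steps 1, 2, 5, 6, 7; the branch 3, 4, 5, 6, 7 is equally long).

**Steps most likely to fail**

Step 5. Several processes could defeat the annulation:
- The acyl ligand may migrate to the aryloxy-bearing carbon faster than O1 adds there, which reverses the orientation of the alkyne.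
- The acetic acid released by the oxidant may add to the ynol ether.
- The hindered acyl rhodacycle may decarbonylate.
- The alkyne may lose silicon early and then dimerise.

The fallback is the polar alkynone route to chromones, which is known chemistry. It sets out from 4 and 10 and comes back at 13, so steps 5 and 6 are both bypassed. The phenol of 4 is deprotonated with LiN(SiMe3)2 in THF at −78 °C. Acetylide 10, generated from 8 as in step 4 but not silylated, is then added to the aldehyde. After an NH4Cl quench this should give racemic 1-[2-hydroxy-4,6-bis(methoxymethoxy)-3-(3-methylbut-2-en-1-yl)phenyl]-3-(4-methoxyphenoxy)prop-2-yn-1-ol F1. Neutral oxidation of this benzylic, propargylic alcohol with MnO2 in CH2Cl2 removes the carbinol centre and gives 1-[2-hydroxy-4,6-bis(methoxymethoxy)-3-(3-methylbut-2-en-1-yl)phenyl]-3-(4-methoxyphenoxy)prop-2-yn-1-one F2. The phenol of F2 closes 6-endo-dig (K2CO3, acetone, rt) onto the aryloxy-bearing alkyne carbon, which is both the Michael terminus and the oxygen-stabilised position. This gives 13.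

Step 2. A MOM group may be transferred to the hindered hydroxyl between CHO and prenyl instead of the C6 hydroxyl, and that material would lead on to the 6-prenyl series. The fallback sets out from 1 and comes back at 4. It reverses the order of events, so that the single free hydroxyl dictates where the prenyl group goes.
- Symmetric 1 is bis-protected (MOMCl, i-Pr2NEt, CH2Cl2) to 2-hydroxy-4,6-bis(methoxymethoxy)benzaldehyde F3. The two ortho hydroxyls are equivalent here, so no regiochemical question arises.
- Tsuji-Trost-type decarboxylative O-allylation gives the tertiary ether 2,4-bis(methoxymethoxy)-6-[(2-methylbut-3-en-2-yl)oxy]benzaldehyde F4. The reagents are tert-butyl 2-methylbut-3-en-2-yl carbonate and Pd(PPh3)4 (zerovalent palladium) in THF at 0 °C.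
- Aromatic Claisen rearrangement (PhMe, 110 °C) can end only at the one open ortho carbon. It inverts the 1,1-dimethylallyl unit to a prenyl group and gives 4.

Step 7. The liberated 7-hydroxyl may close onto the prenyl alkene under acid (chroman formation), or the C2 aryloxy group may be solvolysed. The fallback is an acid-free endgame with silyl ethers. It sets out from 3 and comes back at 14.
- Compound 3 is bis-silylated (t-BuMe2SiCl, imidazole, CH2Cl2, 0 °C), with the same chelation and steric bias as in step 2. This gives 4,6-bis[(tert-butyldimethylsilyl)oxy]-2-hydroxy-3-(3-methylbut-2-en-1-yl)benzaldehyde F5.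
- F5 is annulated with 11 under the conditions of step 5 to 5,7-bis[(tert-butyldimethylsilyl)oxy]-2-(4-methoxyphenoxy)-8-(3-methylbut-2-en-1-yl)-3-(trimethylsilyl)-4H-chromen-4-one F6.
- One treatment with Bu4NF/AcOH in THF at 0 °C cleaves both O-Si bonds and the C3-Si bond and gives 14.

**Further compounds**
F1 | step 5 | 1-[2-hydroxy-4,6-bis(methoxymethoxy)-3-(3-methylbut-2-en-1-yl)phenyl]-3-(4-methoxyphenoxy)prop-2-yn-1-ol (racemic) | COCOc1cc(OCOC)c(C(O)C#COc2ccc(OC)cc2)c(O)c1CC=C(C)C
F2 | step 5 | 1-[2-hydroxy-4,6-bis(methoxymethoxy)-3-(3-methylbut-2-en-1-yl)phenyl]-3-(4-methoxyphenoxy)prop-2-yn-1-one | COCOc1cc(OCOC)c(C(=O)C#COc2ccc(OC)cc2)c(O)c1CC=C(C)C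
F3 | step 2 | 2-hydroxy-4,6-bis(methoxymethoxy)benzaldehyde | O=Cc1c(O)cc(OCOC)cc1OCOC
F4 | step 2 | 2,4-bis(methoxymethoxy)-6-[(2-methylbut-3-en-2-yl)oxy]benzaldehyde | O=Cc1c(OC(C)(C)C=C)cc(OCOC)cc1OCOC
F5 | step 7 | 4,6-bis[(tert-butyldimethylsilyl)oxy]-2-hydroxy-3-(3-methylbut-2-en-1-yl)benzaldehyde | O=Cc1c(O[Si](C)(C)C(C)(C)C)cc(O[Si](C)(C)C(C)(C)C)c(CC=C(C)C)c1O
F6 | step 7 | 5,7-bis[(tert-butyldimethylsilyl)oxy]-2-(4-methoxyphenoxy)-8-(3-methylbut-2-en-1-yl)-3-(trimethylsilyl)-4H-chromen-4-one | CC(C)=CCc1c(O[Si](C)(C)C(C)(C)C)cc(O[Si](C)(C)C(C)(C)C)c2c1oc(Oc1ccc(OC)cc1)c([Si](C)(C)C)c2=O
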